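The rate constants were drawn at random within sensible limits; the flask was simulated.

We charge more solid reagent than substrate, 3.00 charges of it, so substrate is the limiting reagent.

substrate 1.0 M; solid reagent 3.00 M; free catalyst 10 mM; time 2.0 h

    partner + free catalyst ⇌ catalyst intermediate A (K1 = 2.7 /M, k1 = 0.29 /M/s)
    solid reagent ⇌ partner, rate k2*(cs2 - [partner]) while solid is left; crystals form when [partner] > cs2 (cs2 = 0.48 M, k2 = 3.2 × 10⁻⁴ /s)
    substrate + catalyst intermediate A → catalyst intermediate B (k3 = 0.10 /M/s)
    catalyst intermediate C ⇌ free catalyst + target (K4 = 2.2 M, k4 = 0.25 /s)
    substrate + released group ⇌ idle adduct, settled at all times (K5 = 1.5 /M)
    catalyst intermediate B ⇌ released group + catalyst intermediate C (K6 = 1.9 M, k6 = 0.45 /s)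

- what is said of released group includes idle adduct
- solid reagent is a solid; its amount is given per volume of the solution
- at the start none of the solid reagent is in solution
- run time (flask): 2.0 h

- how much target there is at 2.0 h, in percent of the substrate charged
- the change that raises the amount of target at 2.0 h, in percent of the substrate charged most ("none" if none brings more than 2 percentage points) (delta / epsilon / zeta / none)
- amount of target at 2.0 h, in percent of the substrate charged, after zeta

- delta: doubling the amount of free catalyst, all else as stated
- epsilon: doubling the solubility in step 2, all else as stated
- zeta: doubling the dissolution coefficient of step 2, all else as stated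

- The puzzle is that each target takes up one partner, yet a saturated solution holds a fraction 0.480 of the substrate charge, about half.
- Partner passes through the solution, so the measure is a flow: dissolution coefficient times solubility times time, over the substrate charge, gives 111%; this is the feed ceiling, the fraction of the substrate charge the dissolution step can deliver into a solution kept empty.
- The ceiling clears the charge, but the feed shrinks by the share of saturation standing in solution, and the partner still standing at the end is not yet target.
- If partner stands at half of saturation throughout, target is 31.3%; at a quarter it is 70.9%, and that range is as far as our reckoning goes.
- Epsilon and zeta each raise the ceiling to 222%, while delta leaves it at 111%; with partner standing, epsilon's feed stays ahead of zeta's, so we pick epsilon.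
- The forecast gives 58%, inside our range, then 71% after zeta, and picks epsilon: “dissolution is faster than zeta”.
- The simulation gives 58.2%, 71.6% after zeta, and epsilon as best, with a gain of 20 percentage points, so the forecast held.
- In the flask, dissolution ran throughout with solid reagent present, 73.4% of its charge at 2.00 h, so delivery reads 79.8% of the substrate charge, 71.9% of the ceiling, with partner at 28.6% of saturation at 1.00 h; less the 21.2% of the charge standing as partner at 2.00 h it leaves 58.7%, beside the target reading of 58.2%. In the neighbour flask with 0.0025 M of free catalyst, the ceiling is the same 111%, delivery reads 60.1% of the substrate charge, and at 2.00 h that divides into 31.1% standing as partner and 28.9% as target.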